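**Retrosynthetic overview**
1. Asplenetin comes from global O-demethylation of its pentamethyl ether. This is the last step and changes no skeletal bond.
2. Ring C is cut at the O1-C2 carbon-oxygen bond. The ortho-phenol oxygen of a ring-A alkyl aryl ketone is joined to the activated amide carbon of a ring-B benzamide (an aroyl chloroiminium salt). The tethered enolate then closes C3 onto C2 and morpholine leaves.
3. The ring-A ketone comes from 3,5-dimethoxyphenol and 5-methylhexanoic acid by ortho Friedel-Crafts acylation. C2 of the acid becomes C3 of the flavone, and its C3-C6 tail is the 3-methylbutyl group.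
4. Rings A and B are bought. Ring C is the only ring made (step 2).

Assumption: the target has no stereocentre and is achiral, so there is no enantiomer to select and the SMILES is taken as it stands.

**Step 1**
Reactants: 1 3,5-dimethoxyphenol; 2 5-methylhexanoic acid
Product: 3 1-(2-hydroxy-4,6-dimethoxyphenyl)-5-methylhexan-1-one
Conditions: 2 (1.1 equiv), BF3·OEt2 (solvent), 85 °C, 3 h; then aq. NaOAc
Reagents that add atoms: none
Why: Friedel-Crafts acylation with the free acid under BF3 (O-acylation, then Fries shift), in which the boron chelate between the phenol oxygen and the new ketone steers the acyl group ortho to OH and the deactivated product does not acylate twice; no stereocentre is formed.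

**Step 2**
Reactants: 3 1-(2-hydroxy-4,6-dimethoxyphenyl)-5-methylhexan-1-one; 4 trimetozine [morpholin-4-yl(3,4,5-trimethoxyphenyl)methanone]
Product: 8 asplenetin pentamethyl ether [5,7-dimethoxy-3-(3-methylbutyl)-2-(3,4,5-trimethoxyphenyl)-4H-chromen-4-one], via chloroiminium chloride 5 (not isolated), via aryloxyiminium chloride 6 (not isolated), via 2-morpholinoflavanone aminal 7 (not isolated)
Conditions: (a) 4 (1.2 equiv), (COCl)2 (1.3 equiv), CH2Cl2, 0 °C to rt, 2 h, evaporate; (b) 3, iPr2NEt (3.5 equiv), ClCH2CH2Cl, 0 °C, 30 min; (c) MgBr2·OEt2 (1.5 equiv), rt to 50 °C, 6 h; (d) AcOH, 60 °C, 1 h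
Reagents that add atoms: none
Why: Proposed new method: O-imidoylative flavone annulation, in which the phenoxide of 3 displaces chloride from the benzamide-derived chloroiminium salt 5 and so makes the O1-C2 bond that stays in the target; the cationic carbon of 6 is far more electrophilic than the ester carbonyl of a Baker-Venkataraman substrate, so the magnesium enolate raised by MgBr2·OEt2/iPr2NEt soft enolisation closes C3 onto it by a favoured 6-(enolendo)-exo-trig path to aminal 7 (enolate O-attack is reversible, and if halide returns 6 to 5 the enolate attacks 5 at carbon first and the phenoxide then closes to the same 7); acid then protonates morpholine so that it, not the aryl oxide, leaves and 7 collapses to the conjugated pyranone; the closest known reaction types are the Vilsmeier-Haack chromone and isoflavone syntheses from o-hydroxyaryl ketones with DMF-derived chloroiminium salts and the Baker-Venkataraman rearrangement followed by cyclodehydration, neither yet run with an aryl amide salt to bring in the 2-aryl group; the two transient stereocentres of 7 are erased.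

**Step 3**
Reactants: 8 asplenetin pentamethyl ether
Product: 9 asplenetin [5,7-dihydroxy-3-(3-methylbutyl)-2-(3,4,5-trihydroxyphenyl)-4H-chromen-4-one]
Conditions: BBr3 (12 equiv), CH2Cl2, -78 °C to rt, 24 h, argon; then ice/1 M HCl, degassed work-up
Reagents that add atoms: none
Why: Lewis-acid aryl methyl ether cleavage (BBr3 demethylation), in which boron binds each ether oxygen and bromide removes the methyl group by SN2, with the 5-OMe helped by chelation to C4=O, while the saturated side chain and the pyranone are inert; no stereocentre is present.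

**Compound list**
1 | 3,5-dimethoxyphenol | COc1cc(O)cc(OC)c1 | starting material
2 | 5-methylhexanoic acid | CC(C)CCCC(=O)O | starting material
3 | 1-(2-hydroxy-4,6-dimethoxyphenyl)-5-methylhexan-1-one | CC(C)CCCC(=O)c1c(O)cc(OC)cc1OC | intermediate
4 | trimetozine, morpholin-4-yl(3,4,5-trimethoxyphenyl)methanone | COc1cc(cc(OC)c1OC)C(=O)N1CCOCC1 | starting material
5 | 4-[chloro(3,4,5-trimethoxyphenyl)methylidene]morpholin-4-ium chloride | COc1cc(cc(OC)c1OC)C(Cl)=[N+]1CCOCC1.[Cl-] | intermediate (not isolated)
6 | 4-{[3,5-dimethoxy-2-(5-methylhexanoyl)phenoxy](3,4,5-trimethoxyphenyl)methylidene}morpholin-4-ium chloride | CC(C)CCCC(=O)c1c(OC)cc(OC)cc1OC(=[N+]1CCOCC1)c1cc(OC)c(OC)c(OC)c1.[Cl-] | intermediate (not isolated)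
7 | 5,7-dimethoxy-3-(3-methylbutyl)-2-(morpholin-4-yl)-2-(3,4,5-trimethoxyphenyl)-2,3-dihydro-4H-chromen-4-one, racemic mixture of diastereomers | CC(C)CCC1C(=O)c2c(OC)cc(OC)cc2OC1(N1CCOCC1)c1cc(OC)c(OC)c(OC)c1 | intermediate (not isolated)
8 | asplenetin pentamethyl ether, 5,7-dimethoxy-3-(3-methylbutyl)-2-(3,4,5-trimethoxyphenyl)-4H-chromen-4-one | CC(C)CCc1c(-c2cc(OC)c(OC)c(OC)c2)oc2cc(OC)cc(OC)c2c1=O | intermediate
9 | asplenetin, 5,7-dihydroxy-3-(3-methylbutyl)-2-(3,4,5-trihydroxyphenyl)-4H-chromen-4-one (achiral) | CC(C)CCc1c(-c2cc(O)c(O)c(O)c2)oc2cc(O)cc(O)c2c1=O | target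

Total step count: 3
Longest linear sequence: 3

**Steps most likely to fail**

**Step 2, the proposed new annulation.**
- Risks:
  - Traces of water could turn 6 into the plain aryl ester.
  - Enolisation of the twisted, hindered ketone could be slow.
  - Salt 5 could attack the electron-rich ring-A carbons.
  - Chloride could dealkylate the morpholinium unit on long heating.
- Fallback (known chemistry): it sets out from 3 and comes back at 8.
  - The phenol of 3 is acylated with commercial 3,4,5-trimethoxybenzoyl chloride (pyridine, cat. DMAP, rt). This gives 3,5-dimethoxy-2-(5-methylhexanoyl)phenyl 3,4,5-trimethoxybenzoate F1.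
  - A Baker-Venkataraman rearrangement (KOH, pyridine, 50 °C, then AcOH) moves the aroyl group to carbon. This gives 1-(2-hydroxy-4,6-dimethoxyphenyl)-2-(3-methylbutyl)-3-(3,4,5-trimethoxyphenyl)propane-1,3-dione F2.
  - Acid cyclodehydration (cat. H2SO4, AcOH, 100 °C) closes the O1-C2 bond to 8.

**Step 3, fivefold demethylation.**
- Risks: the 7-OMe is the slowest ether to cleave, and the free pyrogallol ring oxidises easily, so partly methylated or darkened material is possible.
- Fallback: it replaces methyl by benzyl so that the last step is a neutral hydrogenolysis. It sets out from 2 and comes back at 9.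
  - Phloroglucinol is acylated with 2 (BF3·OEt2, 85 °C) to give 5-methyl-1-(2,4,6-trihydroxyphenyl)hexan-1-one F3.
  - Two hydroxyls are benzylated, leaving one chelated ortho-OH free (BnBr 2.1 equiv, K2CO3, acetone, reflux). This gives 1-[2,4-bis(benzyloxy)-6-hydroxyphenyl]-5-methylhexan-1-one F4.
  - Commercial 3,4,5-tris(benzyloxy)benzoic acid is converted with (COCl)2 and cat. DMF into 3,4,5-tris(benzyloxy)benzoyl chloride F5.
  - The lithium dianion of F4 (LiN(SiMe3)2 3 equiv, THF, -78 °C) is C-aroylated with F5. This gives 1-[2,4-bis(benzyloxy)-6-hydroxyphenyl]-2-(3-methylbutyl)-3-[3,4,5-tris(benzyloxy)phenyl]propane-1,3-dione F6.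
  - Treatment with p-TsOH in refluxing toluene cyclodehydrates F6 to 5,7-bis(benzyloxy)-3-(3-methylbutyl)-2-[3,4,5-tris(benzyloxy)phenyl]-4H-chromen-4-one F7.
  - Hydrogenolysis (H2, 1 atm, Pd/C, EtOAc/MeOH) frees all five phenols. The tetrasubstituted C2=C3 bond is not touched, and the product is 9.

**Step 1, regiochemistry of the acylation.**
- Risks: some para-acyl isomer (4-hydroxy-2,6-dimethoxyphenyl ketone) or unrearranged aryl ester may form alongside 3.
- Fallback: it uses a threefold-symmetric arene, so only one acylation product can form. It sets out from 2 and comes back at 3.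
  - Acid 2 is converted with SOCl2 into 5-methylhexanoyl chloride F8.
  - F8 acylates commercial 1,3,5-trimethoxybenzene (AlCl3, CH2Cl2, 0 °C) to give 5-methyl-1-(2,4,6-trimethoxyphenyl)hexan-1-one F9.
  - BCl3 (CH2Cl2, -10 °C) cleaves only a methoxy group chelated to the ketone and gives 3.

**Further compounds**
F1 | step 2 | 3,5-dimethoxy-2-(5-methylhexanoyl)phenyl 3,4,5-trimethoxybenzoate | CC(C)CCCC(=O)c1c(OC)cc(OC)cc1OC(=O)c1cc(OC)c(OC)c(OC)c1
F2 | step 2 | 1-(2-hydroxy-4,6-dimethoxyphenyl)-2-(3-methylbutyl)-3-(3,4,5-trimethoxyphenyl)propane-1,3-dione (racemic, enolisable) | CC(C)CCC(C(=O)c1c(O)cc(OC)cc1OC)C(=O)c1cc(OC)c(OC)c(OC)c1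
F3 | step 3 | 5-methyl-1-(2,4,6-trihydroxyphenyl)hexan-1-one | CC(C)CCCC(=O)c1c(O)cc(O)cc1O
F4 | step 3 | 1-[2,4-bis(benzyloxy)-6-hydroxyphenyl]-5-methylhexan-1-one | CC(C)CCCC(=O)c1c(O)cc(OCc2ccccc2)cc1OCc1ccccc1
F5 | step 3 | 3,4,5-tris(benzyloxy)benzoyl chloride | O=C(Cl)c1cc(OCc2ccccc2)c(OCc2ccccc2)c(OCc2ccccc2)c1
F6 | step 3 | 1-[2,4-bis(benzyloxy)-6-hydroxyphenyl]-2-(3-methylbutyl)-3-[3,4,5-tris(benzyloxy)phenyl]propane-1,3-dione (racemic, enolisable) | CC(C)CCC(C(=O)c1c(O)cc(OCc2ccccc2)cc1OCc1ccccc1)C(=O)c1cc(OCc2ccccc2)c(OCc2ccccc2)c(OCc2ccccc2)c1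
F7 | step 3 | 5,7-bis(benzyloxy)-3-(3-methylbutyl)-2-[3,4,5-tris(benzyloxy)phenyl]-4H-chromen-4-one | CC(C)CCc1c(-c2cc(OCc3ccccc3)c(OCc3ccccc3)c(OCc3ccccc3)c2)oc2cc(OCc3ccccc3)cc(OCc3ccccc3)c2c1=O
F8 | step 1 | 5-methylhexanoyl chloride | CC(C)CCCC(=O)Cl
F9 | step 1 | 5-methyl-1-(2,4,6-trimethoxyphenyl)hexan-1-one | CC(C)CCCC(=O)c1c(OC)cc(OC)cc1OC
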